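Readings and results come from a simulation from invented constants, noise included.

The vessel is closed, stirred and held at constant temperature. Maple is the flask in question, and alder is a hotter twin.

| flask | substrate | partner | initiator | temperature | remark | time |
|---|---|---|---|---|---|---|
| maple | 26 mM | 27.3 mM | 2.3 mM | 80 °C | the very flask that is asked about, followed so far |  |
| alder | 26 mM | 27.3 mM | 2.3 mM | 86 °C | run made earlier |  |
| flask | 26 mM | 27.3 mM | 2.3 mM | 80 °C |  | 8.0 d |

| run | time / d | product / % | substrate / % |
|---|---|---|---|
| maple | 0.625 | 38.2 | 33.5 |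
| maple | 1.04 | 48.9 | 19.3 |
| maple | 1.67 | 58.8 | 14.2 |
| maple | 3.00 | 68.9 | 9.7 |
| maple | 5.00 | 76.4 | 6.9 |
| maple | 8.00 | 82.3 | 4.1 |
| alder | 0.625 | 47.4 | 22.9 |
| alder | 1.04 | 57.4 | 17.7 |
| alder | 1.67 | 67.3 | 13.7 |
| alder | 3.00 | 75.2 | 8.9 |
| alder | 5.00 | 80.8 | 6.4 |
| alder | 8.00 | 86.1 | 2.0 |

(standard deviation of a reading: 1 percentage point)

- north: at 8.0 d add partner, 100% of the amount charged, then wait 8.0 d
- north-east: change nothing and wait 8.0 d more
- north-west: at 8.0 d raise the temperature by 20 K, then wait 8.0 d
- south: at 8.0 d take out 90% of the by-product then present, then wait 8.0 d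

* product, in percent of the substrate first charged, at 8.0 d
* the remedy with the largest gain of product, or "none" below 2 percentage points (north / north-east / north-west / south / none)
* product present, in percent of the substrate first charged, after north
* product present, in percent of the substrate first charged, after south

Work in fractions of the substrate charged. Add substrate and product in maple, and look at the shortfall from the charge. Take it as two parts: a parked share proportional to free substrate, and a steady loss. Call the mean rate of that loss the leak rate. Solve from the last two readings, each with scatter 1 percentage point: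

shortfall at 5.00 d: 16.7%; at 8.00 d: 13.6%

parked per unit of substrate: 1.89

leak rate: 0.00731 d⁻¹

pool still able to react in maple: 11.9%

Now turn each setting in maple. The reading at 8.0 d is 82.3%.

Partner: free partner is 22.7%, more than the pool, so adding partner buys pace. Expect product near the mark 88.3%, the charge less the leak.

Waiting: treat the pool's fall as pseudo-first-order, from the substrate readings. That reckons a gain of 3 points.

Heat: alder gives a leak rate of 0.0123 d⁻¹. That is 1.68 times maple's, while the first product reading rises 1.24 times. So, as far as these scattered readings tell, the leak rose further in alder than the pace did.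

By-product: the reckoning gives no pace here. Hold south under the same mark.

The forecast says 82.3%, north, 98% after north and 94% after south: "Adding partner raises it about fivefold". My mark for north is lower than its number.

    initiator → 2 initiating radical (k = 5.02 × 10⁻⁷ s⁻¹, Ea = 129 kJ mol⁻¹)
    substrate + initiating radical → capped initiator + first chain carrier (k = 1.98 × 10⁵ M⁻¹ s⁻¹, Ea = 11.0 kJ mol⁻¹)
    substrate ⇌ dormant form (K = 1.44, k = 1.21 × 10⁻⁵ s⁻¹, Ea = 118 kJ mol⁻¹, ΔH = −58.0 kJ mol⁻¹)
    partner + first chain carrier ⇌ product + second chain carrier (K = 1.50, k = 4560 M⁻¹ s⁻¹, Ea = 40.0 kJ mol⁻¹, ΔH = −42.0 kJ mol⁻¹)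
    2 first chain carrier → ended chains (k = 1.80 × 10⁸ M⁻¹ s⁻¹, Ea = 12.0 kJ mol⁻¹)
    substrate + second chain carrier → by-product + first chain carrier (k = 3950 M⁻¹ s⁻¹, Ea = 18.0 kJ mol⁻¹)
    (constants at 80 °C)

Maple gives 81.7%. North gains 9.6 points and reaches 91.3%; south reaches 87.0%. The forecast parts from the flask on these two. The leak reckoned to 8.0 d is 5.85%, and maple's capped initiator is 1.35 mM of 26 mM, or 5.19%. North stands 3 points above the mark. Take the neighbour flask, like maple but with 16 mM of substrate. Its capped initiator is 1.35 mM, as in maple. Carry the leak as an amount: 9.50% of this smaller charge, so the mark is 90.5%. That neighbour flask gives 90.1%.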